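## The problem

Compound 31 is a trans-fused decalin with five contiguous stereocentres, C4, C5, C10, C9 and C8, two of them quaternary. Labdane-type numbering is used throughout: ring A is C1–C5 and C10, ring B is C5–C10; C4 carries methyl C18 and carboxyl C19, C10 carries methyl C20, C8 carries carboxyl C17, C9 carries the chain C11–C12 ending in the butenolide C13–C16; β is the face of C20. The carboxyl C19 is axial and syn to C20, and because C4 is quaternary no equilibration can produce this arrangement; C4 must therefore be fixed early, as one enantiomer, and is then the natural source of control for the ring stereocentres. C5, C10 and C9 have to come out of one stereospecific event, since the trans ring fusion and the cis relation of C20 and C11 cannot be adjusted afterwards. C8 alone bears an acidic hydrogen, and its wanted configuration (C17 equatorial, trans to C11) is the stable one, so it can be left to a late equilibration. The α-substituted butenolide does not tolerate hydroxide, thiolates, hydrides, strong base or hydrogenation, so it must be attached last and both carboxyl groups must then be unmasked under acid; the axial, neopentyl C19 ester also resists saponification, which is why both acids are carried as tert-butyl esters. The feature that opens the molecule is ring B: C10 carries a methyl group and C9 a carbon (C11) that can be a formyl group, so ring B is the adduct of an (E)-3-methyl-2-enal C9=C10 and a diene C5=C6–C7=C8, with the ring A carbons C1–C4 as the tether from C10 to C5. Endo addition of that enal reproduces C20 cis to C11 and C5–H anti to C20, and the gem-disubstituted C4, sitting on the tether next to the diene, is placed to choose the diene face.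

## Retrosynthesis

**C12–C13 and the acid groups.** The target 31 is taken back to its di-tert-butyl ester 30, and 30 is cut between C12 and C13 into the vinyl decalin 27 and 3-bromofuran-2(5H)-one 28. Hydroboration of the vinyl group followed by a B-alkyl Suzuki–Miyaura coupling joins an sp3 carbon to the α-carbon of the butenolide in one operation. This is preferred to building the lactone on the chain, because the sensitive ring then sees only one further step. That step is an acidolysis, which is why both carboxyls are tert-butyl esters: a methyl ester at the hindered C19 would need a thiolate, and free acids would interfere with the borane. The forward reaction must spare a base-sensitive bromolactone.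

**C11=C12, C17 and C8.** Diester 27 comes from acid 26 and this from aldehyde 25, the equatorial epimer of the aldehyde obtained by oxidizing alcohol 23. Alcohol 23 is the desilylated form of 22, whose vinyl group is made from the C9 aldehyde 20 and the one-carbon ylide of 21 (cut C11=C12). Aldehyde 20 is the hydrogenated form of the cycloadduct 19. These steps only adjust oxidation levels, with one change of configuration: C17 leaves the cycloaddition cis to C11 and is turned into the trans, equatorial position at the aldehyde stage, where the axial formyl group is pressed against C20. A (Z)-configured diene terminus would give the right C8 directly, but such dienes barely reach the reactive conformation, so epimerization is the better price.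

**C5–C10 and C8–C9 (key disconnection).** Octalin aldehyde 19 is cut across ring B into the acyclic trienal 18. Both rings, two skeletal bonds and four stereocentres (C5, C8, C9, C10) disappear, and the precursor keeps only the quaternary centre C4 and three alkenes of defined geometry. The activating carbonyl sits at the dienophile terminus and becomes C11, so a Lewis acid can be used at low temperature. Cutting ring A instead (C3–C4 and C5–C10) would force two quaternary carbons to form in one thermal step. The forward reaction must be endo-selective and must add to one diene face under the influence of C4 alone.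

**The trienal.** Enal 18 is the oxidation product of allylic alcohol 17, which is freed from the bis-silyl ether 16 by removing the more labile TBS group; 16 is the TBDPS ether of dienol 15. Dienol 15 comes from the dienoate 14 by reduction, and 14 is cut at C5=C6 into the α-quaternary aldehyde 12 and triethyl 4-phosphonocrotonate 13. The vinylogous Horner–Wadsworth–Emmons reaction delivers the (E,E)-diene with C17 as an ester that is reduced selectively beside the hindered tert-butyl ester. Two silyl groups of different acid stability let C11 be unveiled while C17 stays protected.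

**C4.** Aldehyde 12 is reached from hydroxy ester 11 and this from the mixed malonate 10, the tert-butyl ester of half-ester 9. Half-ester 9 is the product of enzymatic desymmetrization of the prochiral dimethyl malonate 8. This sets the all-carbon quaternary centre without an auxiliary and from a symmetric diester. The half-ester distinguishes the two carboxyls, so the acid becomes C19 (as the tert-butyl ester) and the methyl ester becomes C5. The forward step must be enantioselective for a long, lipophilic chain.

**C3–C4 and C9=C10.** Diester 8 is cut at C3–C4 into dimethyl methylmalonate 6 and the allylic-ether chloride 5. Chloride 5 comes from alcohol 4 and ester 3, which is cut at C9=C10 into 5-chloropentan-2-one 1 and triethyl phosphonoacetate 2. The (E) geometry of the future dienophile is thus fixed in the first step, on cheap material where the minor isomer can be removed.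

## Roads not taken

**Alternative 1:** Ring A is cut at C1–C10 and C4–C5. In the forward direction the trisubstituted enal A1 (C5=C10, with the methyl and the formyl carbon that becomes C9 on C10, and a C6–C8 chain ending in the C17 ester) reacts with the 1-amino-3-siloxy diene A2 under a chiral Lewis acid or hydrogen-bond catalyst; acid work-up gives the cyclohexenone aldehyde A3. Merits: the absolute configuration comes from a catalyst available in both hands, C5 and the quaternary C10 are set in one intermolecular step from two achiral pieces, and the run-up is shorter and more convergent than the thirteen steps that precede 19. Weak points for this target: A1 is α,β-disubstituted and therefore a sluggish dienophile compared with the α-substituted acroleins for which this catalysis is best established. A3 contains one ring and two of five stereocentres. Ring B still has to be closed at C8–C9 with control of both centres, C11 has to be attached to a carbon that ends up oxygenated, and the C4 substituents have to be installed next to a C3 carbonyl that must later be removed. In the source of absolute configuration and in convergence this road is better. The chosen plan sets against it a single step that delivers both rings and four stereocentres, with C9 and C8 already carrying C11 and C17 at useful oxidation levels.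

**Alternative 2:** The cut is C4–C5 inside ring A. The six-membered lactone A4 (C19 as the carbonyl, oxygen on C1, and C1 bearing the C10=C5 alkenyl group) is converted into its silyl ketene acetal, which rearranges [3,3] through an enforced boat: C4–C5 forms, O–C1 breaks, and ring A appears as the cyclohexene acid A5. Merits: the hardest bond of the molecule, quaternary C4 next to C5, is made with a relative configuration dictated by the ring-locked ketene acetal, and the absolute configuration comes from a secondary carbinol that is easy to make. C19 arrives as the free acid in its axial position. Weak points: A5 is ring A only, with C10 still trigonal. Ring B, the quaternary C10 with trans fusion, C9 and C8 all remain, and annulating onto a trisubstituted alkene to create C10 is a second hard problem. In the certainty of the C4 configuration this road is superior to the chosen plan, whose weakest point is exactly the influence of C4 on the diene face. The chosen plan answers with step economy: after its key step no carbon–carbon bond of the decalin is missing.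

**Alternative 3:** Ring A is cut at C3–C4 and C5–C10, so that ring B becomes the tether. The triene A6 carries a (Z)-2-methyl enoate C4=C5 and a diene C10=C1–C2=C3 whose terminus C10 bears the methyl group, with C8 and C9 already configured on the chain. Heating closes ring A as a cyclohexene and ring B through the tether to give octalin A7. Merits: both quaternary carbons form in the key step. C17 and the C11–C12 arm are in place with their final configuration, so there is no late epimerization and no homologation, and the end game is shorter than the one that follows 19. Weak points: the dienophile is trisubstituted with its activating group on the inner carbon, the diene terminus is 1,1-disubstituted with a cis methyl group that disfavours the reactive conformation, and both bonding termini become quaternary. The reaction therefore needs high temperature, gets little help from Lewis acids, and has weak endo/exo and facial control from the remote centres C8 and C9. The (Z)-enoate and two acyclic stereocentres also lengthen the run-up. Its product is closer to the target than 19. The chosen plan offers a cycloaddition that is Lewis-acid activated at low temperature, forms only one quaternary centre at the bonding termini and follows a well-understood endo preference.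

Key step: step 14

Assumption: pig liver esterase is taken to give the (R)-half-ester 9, the sense known for dimethyl 2-alkyl-2-methylmalonates with an unbranched chain of five or more carbons; the steps after 9 are written for this sense.
Assumption: 3-bromofuran-2(5H)-one 28 and methyltriphenylphosphonium bromide 21 are purchased.

## Route

Step 1
Reactants: 1 5-chloropentan-2-one; 2 triethyl phosphonoacetate
Product: 3 ethyl (E)-6-chloro-3-methylhex-2-enoate
Conditions: NaH, THF, 0 °C to rt; (E)-isomer separated by chromatography
Reagents that add atoms: none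
Why: Horner–Wadsworth–Emmons olefination of a methyl ketone; the stabilized phosphonate anion gives mainly the (E)-enoate (ester trans to the longer chain), the minor (Z)-isomer is removed at this cheap stage, and the primary chloride is inert to the anion.

Step 2
Reactants: 3 ethyl (E)-6-chloro-3-methylhex-2-enoate
Product: 4 (E)-6-chloro-3-methylhex-2-en-1-ol
Conditions: i-Bu2AlH, CH2Cl2, −78 °C
Reagents that add atoms: none
Why: 1,2-reduction of a conjugated ester to the allylic alcohol by i-Bu2AlH; alkene geometry and the alkyl chloride are untouched at low temperature.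

Step 3
Reactants: 4 (E)-6-chloro-3-methylhex-2-en-1-ol
Product: 5 tert-butyl-[(E)-6-chloro-3-methylhex-2-enoxy]-dimethylsilane
Conditions: TBSCl, imidazole, DMF, rt
Reagents that add atoms: tert-butyldimethylsilyl chloride, CC(C)(C)[Si](C)(C)Cl
Why: imidazole-promoted silylation of a primary alcohol; the TBS ether masks the future C11 aldehyde through the basic, enzymatic and hydride steps and is later the more acid-labile of two silyl ethers.

Step 4
Reactants: 5 tert-butyl-[(E)-6-chloro-3-methylhex-2-enoxy]-dimethylsilane; 6 dimethyl 2-methylpropanedioate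
Product: 8 dimethyl 2-[(E)-6-(tert-butyldimethylsilyloxy)-4-methylhex-4-enyl]-2-methylpropanedioate, via allylic-ether iodide 7 (not isolated)
Conditions: NaH, DMF, 0 °C; then 5, NaI (1.1 equiv), 60 °C
Reagents that add atoms: none
Why: Finkelstein exchange makes the primary iodide in the flask and the sodium enolate of the methylmalonate displaces it by SN2 to form C3–C4; the product is quaternary, so a second alkylation is impossible.

Step 5
Reactants: 8 dimethyl 2-[(E)-6-(tert-butyldimethylsilyloxy)-4-methylhex-4-enyl]-2-methylpropanedioate
Product: 9 (2R)-2-[(E)-6-(tert-butyldimethylsilyloxy)-4-methylhex-4-enyl]-3-methoxy-2-methyl-3-oxopropanoic acid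
Conditions: pig liver esterase, phosphate buffer (pH 7.5)/DMSO 9:1, rt; then citric acid to pH 4
Reagents that add atoms: water, O
Why: enzymatic desymmetrization of a prochiral 2-alkyl-2-methylmalonate; hydrolysis stops at the half-ester and the quaternary C4 is set by the enzyme's choice between the enantiotopic ester groups, the enantiomeric purity being raised if needed by crystallizing an amine salt of the acid.

Step 6
Reactants: 9 (2R)-2-[(E)-6-(tert-butyldimethylsilyloxy)-4-methylhex-4-enyl]-3-methoxy-2-methyl-3-oxopropanoic acid
Product: 10 1-tert-butyl 3-methyl (2S)-2-[(E)-6-(tert-butyldimethylsilyloxy)-4-methylhex-4-enyl]-2-methylpropanedioate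
Conditions: tert-butyl 2,2,2-trichloroacetimidate, CH2Cl2/cyclohexane, rt
Reagents that add atoms: tert-butyl 2,2,2-trichloroacetimidate, CC(C)(C)OC(=N)C(Cl)(Cl)Cl
Why: O-tert-butylation of the carboxylic acid by the trichloroacetimidate (the acid protonates the imidate and the tert-butyl cation is captured on oxygen), so the hindrance at the quaternary carbon does not matter and no added Lewis acid endangers the TBS ether; this fixes the free acid as the future C19.

Step 7
Reactants: 10 1-tert-butyl 3-methyl (2S)-2-[(E)-6-(tert-butyldimethylsilyloxy)-4-methylhex-4-enyl]-2-methylpropanedioate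
Product: 11 tert-butyl (2S,6E)-8-(tert-butyldimethylsilyloxy)-2-(hydroxymethyl)-2,6-dimethyloct-6-enoate
Conditions: LiBH4, THF, 0 °C to rt
Reagents that add atoms: none
Why: LiBH4 reduces the methyl ester of the mixed malonate, which is activated by the second carboxyl, and leaves the bulky tert-butyl ester, the alkene and the silyl ether; C4 is quaternary and cannot epimerize.

Step 8
Reactants: 11 tert-butyl (2S,6E)-8-(tert-butyldimethylsilyloxy)-2-(hydroxymethyl)-2,6-dimethyloct-6-enoate
Product: 12 tert-butyl (2S,6E)-8-(tert-butyldimethylsilyloxy)-2-formyl-2,6-dimethyloct-6-enoate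
Conditions: Dess–Martin periodinane, CH2Cl2, 0 °C to rt
Reagents that add atoms: none
Why: Dess–Martin oxidation of a neopentyl primary alcohol to the aldehyde; the α-carbon is quaternary, so neither enolization nor epimerization can occur.

Step 9
Reactants: 12 tert-butyl (2S,6E)-8-(tert-butyldimethylsilyloxy)-2-formyl-2,6-dimethyloct-6-enoate; 13 triethyl 4-phosphonocrotonate
Product: 14 7-tert-butyl 1-ethyl (2E,4E,6S)-6-[(E)-6-(tert-butyldimethylsilyloxy)-4-methylhex-4-enyl]-6-methylhepta-2,4-dienedioate
Conditions: LiN(SiMe3)2, THF, −78 °C; then 12, −78 °C to rt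
Reagents that add atoms: none
Why: vinylogous Horner–Wadsworth–Emmons olefination; the lithiated phosphonocrotonate reacts at its α-carbon, the new C5=C6 bond is (E) with the bulky aldehyde, and the C7=C8 geometry is carried over from the reagent.

Step 10
Reactants: 14 7-tert-butyl 1-ethyl (2E,4E,6S)-6-[(E)-6-(tert-butyldimethylsilyloxy)-4-methylhex-4-enyl]-6-methylhepta-2,4-dienedioate
Product: 15 tert-butyl (2S,3E,5E)-2-[(E)-6-(tert-butyldimethylsilyloxy)-4-methylhex-4-enyl]-7-hydroxy-2-methylhepta-3,5-dienoate
Conditions: i-Bu2AlH, CH2Cl2, −78 °C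
Reagents that add atoms: none
Why: 1,2-reduction of the unhindered ethyl dienoate to the dienol; the tert-butyl ester on a quaternary carbon is too hindered to react at −78 °C, which is the chemoselectivity the step needs.

Step 11
Reactants: 15 tert-butyl (2S,3E,5E)-2-[(E)-6-(tert-butyldimethylsilyloxy)-4-methylhex-4-enyl]-7-hydroxy-2-methylhepta-3,5-dienoate
Product: 16 tert-butyl (2S,3E,5E)-2-[(E)-6-(tert-butyldimethylsilyloxy)-4-methylhex-4-enyl]-7-(tert-butyldiphenylsilyloxy)-2-methylhepta-3,5-dienoate
Conditions: TBDPSCl, imidazole, CH2Cl2, rt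
Reagents that add atoms: tert-butyldiphenylsilyl chloride, CC(C)(C)[Si](Cl)(c1ccccc1)c1ccccc1
Why: silylation of the dienyl primary alcohol with the acid-stable TBDPS group, chosen so that the TBS ether at C11 can be removed beside it and so that the C17 oxygen is a poor Lewis base in the cycloaddition.

Step 12
Reactants: 16 tert-butyl (2S,3E,5E)-2-[(E)-6-(tert-butyldimethylsilyloxy)-4-methylhex-4-enyl]-7-(tert-butyldiphenylsilyloxy)-2-methylhepta-3,5-dienoate
Product: 17 tert-butyl (2S,3E,5E)-7-(tert-butyldiphenylsilyloxy)-2-[(E)-6-hydroxy-4-methylhex-4-enyl]-2-methylhepta-3,5-dienoate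
Conditions: PPTS (cat.), MeOH, rt
Reagents that add atoms: none
Why: mild acid methanolysis cleaves a primary TBS ether much faster than a TBDPS ether; the tert-butyl ester and the diene are stable to PPTS.

Step 13
Reactants: 17 tert-butyl (2S,3E,5E)-7-(tert-butyldiphenylsilyloxy)-2-[(E)-6-hydroxy-4-methylhex-4-enyl]-2-methylhepta-3,5-dienoate
Product: 18 tert-butyl (2S,3E,5E)-7-(tert-butyldiphenylsilyloxy)-2-methyl-2-[(E)-4-methyl-6-oxohex-4-enyl]hepta-3,5-dienoate
Conditions: MnO2, CH2Cl2, rt; used at once
Reagents that add atoms: none
Why: MnO2 oxidation of an allylic alcohol to the enal with retention of the (E) geometry; silyl ether, ester and diene are not touched.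

Step 14
Reactants: 18 tert-butyl (2S,3E,5E)-7-(tert-butyldiphenylsilyloxy)-2-methyl-2-[(E)-4-methyl-6-oxohex-4-enyl]hepta-3,5-dienoate
Product: 19 tert-butyl (1S,4aS,5S,6S,8aR)-6-[(tert-butyldiphenylsilyloxy)methyl]-5-formyl-1,4a-dimethyl-1,2,3,4,4a,5,6,8a-octahydronaphthalene-1-carboxylate
Conditions: Me2AlCl (1.5 equiv), CH2Cl2, −78 to −20 °C
Reagents that add atoms: none
Why: Concerted, asynchronous [4+2] cycloaddition: Me2AlCl binds the formyl oxygen of 18, lowers the LUMO of the enal C9=C10, and the diene C5–C8 adds suprafacially, the bond C5–C10 to the enal β-carbon being the more advanced; the closest known reaction type is the Lewis-acid-promoted type 1 intramolecular Diels–Alder reaction of (E)-undeca-2,8,10-trienals, including 3-methyl enals that create an angular methyl group. Ring B closes as a cyclohexene by the cycloaddition itself (bonds C5–C10 and C8–C9), and ring A closes in the fused mode as the six-membered tether ring through C5–C10, helped by the geminal substitution at C4. At C10 and C9 the cis relation of C20 and C11 is the (E) geometry of the enal carried over suprafacially. At C5 and C8 the (E,E)-diene places C4 and C17 cis on ring B, and the endo position of the aluminium-bound formyl group, which puts the tether exo, gives the trans ring fusion (C5–H anti to C20) and C17 cis to C11. Beyond endo selectivity the step needs a choice of diene face, that is the sense of the four new centres relative to C4: in the chair-like tether one C4 substituent must be axial and syn to the pseudo-axial C20 methyl, and the flat tert-butoxycarbonyl group takes that site more readily than the methyl group, which would meet a methyl–methyl syn-diaxial contact. The tert-butyl ester and the TBDPS ether are weak ligands for aluminium at low temperature, so the enal is the activated site.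

Step 15
Reactants: 19 tert-butyl (1S,4aS,5S,6S,8aR)-6-[(tert-butyldiphenylsilyloxy)methyl]-5-formyl-1,4a-dimethyl-1,2,3,4,4a,5,6,8a-octahydronaphthalene-1-carboxylate
Product: 20 tert-butyl (1S,4aS,5S,6S,8aR)-6-[(tert-butyldiphenylsilyloxy)methyl]-5-formyl-1,4a-dimethyldecahydronaphthalene-1-carboxylate
Conditions: H2 (1 atm), Pd/C, EtOAc, rt
Reagents that add atoms: none
Why: heterogeneous hydrogenation of the cis-disubstituted ring alkene C6=C7; no stereocentre is formed, and the hindered aldehyde, the silyl ether and the ester are not reduced under these conditions.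

Step 16
Reactants: 20 tert-butyl (1S,4aS,5S,6S,8aR)-6-[(tert-butyldiphenylsilyloxy)methyl]-5-formyl-1,4a-dimethyldecahydronaphthalene-1-carboxylate; 21 methyltriphenylphosphonium bromide
Product: 22 tert-butyl (1S,4aR,5S,6S,8aR)-6-[(tert-butyldiphenylsilyloxy)methyl]-5-ethenyl-1,4a-dimethyldecahydronaphthalene-1-carboxylate
Conditions: 21, KOtBu, THF, 0 °C; then 20, 0 °C to rt
Reagents that add atoms: none
Why: Wittig methylenation forms C11=C12; the small unstabilized ylide adds to hindered aldehydes faster than it enolizes them, and the equatorial formyl group at C9 is also the stable epimer, so C9 keeps its configuration.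

Step 17
Reactants: 22 tert-butyl (1S,4aR,5S,6S,8aR)-6-[(tert-butyldiphenylsilyloxy)methyl]-5-ethenyl-1,4a-dimethyldecahydronaphthalene-1-carboxylate
Product: 23 tert-butyl (1S,4aR,5S,6S,8aR)-5-ethenyl-6-(hydroxymethyl)-1,4a-dimethyldecahydronaphthalene-1-carboxylate
Conditions: TBAF, THF, rt
Reagents that add atoms: none
Why: fluoride cleavage of the silyl ether, driven by the Si–F bond; nothing else in 22 is sensitive to fluoride or to its basicity.

Step 18
Reactants: 23 tert-butyl (1S,4aR,5S,6S,8aR)-5-ethenyl-6-(hydroxymethyl)-1,4a-dimethyldecahydronaphthalene-1-carboxylate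
Product: 25 tert-butyl (1S,4aR,5S,6R,8aR)-5-ethenyl-6-formyl-1,4a-dimethyldecahydronaphthalene-1-carboxylate, via 8β-aldehyde 24 (not isolated)
Conditions: Dess–Martin periodinane, CH2Cl2, rt; aqueous wash; then DBU (cat.), CH2Cl2, rt
Reagents that add atoms: none
Why: Dess–Martin oxidation gives the axial aldehyde 24, whose formyl group is syn-diaxial to the C10 methyl; DBU equilibrates it through the enolate to the equatorial aldehyde 25, trans to the C9 vinyl group, which is the configuration of the target at C8 (thermodynamic control).

Step 19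
Reactants: 25 tert-butyl (1S,4aR,5S,6R,8aR)-5-ethenyl-6-formyl-1,4a-dimethyldecahydronaphthalene-1-carboxylate
Product: 26 1-tert-butyl hydrogen (1S,4aR,5S,6R,8aR)-5-ethenyl-1,4a-dimethyldecahydronaphthalene-1,6-dicarboxylate
Conditions: NaClO2, NaH2PO4, 2-methylbut-2-ene, t-BuOH/H2O, rt
Reagents that add atoms: sodium chlorite, [Na+].[O-]Cl=O
Why: Pinnick oxidation; chlorous acid converts the aldehyde to the acid without epimerizing C8, and 2-methylbut-2-ene traps hypochlorous acid so that the vinyl group is not chlorinated.

Step 20
Reactants: 26 1-tert-butyl hydrogen (1S,4aR,5S,6R,8aR)-5-ethenyl-1,4a-dimethyldecahydronaphthalene-1,6-dicarboxylate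
Product: 27 di-tert-butyl (1S,4aR,5S,6R,8aR)-5-ethenyl-1,4a-dimethyldecahydronaphthalene-1,6-dicarboxylate
Conditions: tert-butyl 2,2,2-trichloroacetimidate, CH2Cl2/cyclohexane, rt
Reagents that add atoms: tert-butyl 2,2,2-trichloroacetimidate, CC(C)(C)OC(=N)C(Cl)(Cl)Cl
Why: the same O-tert-butylation as in step 6; with both carboxyls under one acid-labile group the hydroboration meets no acidic hydrogen and the final deprotection needs no base.

Step 21
Reactants: 27 di-tert-butyl (1S,4aR,5S,6R,8aR)-5-ethenyl-1,4a-dimethyldecahydronaphthalene-1,6-dicarboxylate; 28 3-bromofuran-2(5H)-one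
Product: 30 di-tert-butyl (1S,4aR,5S,6R,8aR)-1,4a-dimethyl-5-[2-(2-oxo-2,5-dihydrofuran-3-yl)ethyl]decahydronaphthalene-1,6-dicarboxylate, via B-alkyl-9-BBN 29 (not isolated)
Conditions: 9-BBN, THF, rt; then 28, PdCl2(dppf) (5 mol %), AsPh3, Cs2CO3, DMF/THF/H2O, rt
Reagents that add atoms: none
Why: anti-Markovnikov hydroboration of the monosubstituted alkene by 9-BBN, then B-alkyl Suzuki–Miyaura coupling of the primary alkylborane with the α-bromo enoate carbon of 28 (oxidative addition to zerovalent palladium, base-assisted transmetalation, reductive elimination) forms C12–C13; room temperature and a carbonate base spare the lactone and the tert-butyl esters.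

Step 22
Reactants: 30 di-tert-butyl (1S,4aR,5S,6R,8aR)-1,4a-dimethyl-5-[2-(2-oxo-2,5-dihydrofuran-3-yl)ethyl]decahydronaphthalene-1,6-dicarboxylate
Product: 31 (1S,4aR,5S,6R,8aR)-1,4a-dimethyl-5-[2-(2-oxo-2,5-dihydrofuran-3-yl)ethyl]decahydronaphthalene-1,6-dicarboxylic acid
Conditions: CF3CO2H/CH2Cl2 1:4, 0 °C to rt
Reagents that add atoms: none
Why: acidolysis of both tert-butyl esters by alkyl–oxygen cleavage, which is insensitive to the hindrance at C4; the butenolide and all stereocentres are stable to trifluoroacetic acid.

## Compound list

1 | 5-chloropentan-2-one | CC(=O)CCCCl | starting material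
2 | triethyl phosphonoacetate | CCOC(=O)CP(=O)(OCC)OCC | starting material
3 | ethyl (E)-6-chloro-3-methylhex-2-enoate | CCOC(=O)/C=C(\C)CCCCl | intermediate
4 | (E)-6-chloro-3-methylhex-2-en-1-ol | OC/C=C(\C)CCCCl | intermediate
5 | tert-butyl-[(E)-6-chloro-3-methylhex-2-enoxy]-dimethylsilane | CC(C)(C)[Si](C)(C)OC/C=C(\C)CCCCl | intermediate
6 | dimethyl 2-methylpropanedioate (dimethyl methylmalonate) | COC(=O)C(C)C(=O)OC | starting material
7 | tert-butyl-[(E)-6-iodo-3-methylhex-2-enoxy]-dimethylsilane | CC(C)(C)[Si](C)(C)OC/C=C(\C)CCCI | intermediate (not isolated)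
8 | dimethyl 2-[(E)-6-(tert-butyldimethylsilyloxy)-4-methylhex-4-enyl]-2-methylpropanedioate | CC(C)(C)[Si](C)(C)OC/C=C(\C)CCCC(C)(C(=O)OC)C(=O)OC | intermediate
9 | (2R)-2-[(E)-6-(tert-butyldimethylsilyloxy)-4-methylhex-4-enyl]-3-methoxy-2-methyl-3-oxopropanoic acid | CC(C)(C)[Si](C)(C)OC/C=C(\C)CCC[C@](C)(C(=O)O)C(=O)OC | intermediate
10 | 1-tert-butyl 3-methyl (2S)-2-[(E)-6-(tert-butyldimethylsilyloxy)-4-methylhex-4-enyl]-2-methylpropanedioate | CC(C)(C)[Si](C)(C)OC/C=C(\C)CCC[C@](C)(C(=O)OC(C)(C)C)C(=O)OC | intermediate
11 | tert-butyl (2S,6E)-8-(tert-butyldimethylsilyloxy)-2-(hydroxymethyl)-2,6-dimethyloct-6-enoate | CC(C)(C)[Si](C)(C)OC/C=C(\C)CCC[C@](C)(C(=O)OC(C)(C)C)CO | intermediate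
12 | tert-butyl (2S,6E)-8-(tert-butyldimethylsilyloxy)-2-formyl-2,6-dimethyloct-6-enoate | CC(C)(C)[Si](C)(C)OC/C=C(\C)CCC[C@](C)(C(=O)OC(C)(C)C)C=O | intermediate
13 | triethyl 4-phosphonocrotonate | CCOC(=O)/C=C/CP(=O)(OCC)OCC | starting material
14 | 7-tert-butyl 1-ethyl (2E,4E,6S)-6-[(E)-6-(tert-butyldimethylsilyloxy)-4-methylhex-4-enyl]-6-methylhepta-2,4-dienedioate | CC(C)(C)[Si](C)(C)OC/C=C(\C)CCC[C@](C)(C(=O)OC(C)(C)C)/C=C/C=C/C(=O)OCC | intermediate
15 | tert-butyl (2S,3E,5E)-2-[(E)-6-(tert-butyldimethylsilyloxy)-4-methylhex-4-enyl]-7-hydroxy-2-methylhepta-3,5-dienoate | CC(C)(C)[Si](C)(C)OC/C=C(\C)CCC[C@](C)(C(=O)OC(C)(C)C)/C=C/C=C/CO | intermediate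
16 | tert-butyl (2S,3E,5E)-2-[(E)-6-(tert-butyldimethylsilyloxy)-4-methylhex-4-enyl]-7-(tert-butyldiphenylsilyloxy)-2-methylhepta-3,5-dienoate | CC(C)(C)[Si](C)(C)OC/C=C(\C)CCC[C@](C)(C(=O)OC(C)(C)C)/C=C/C=C/CO[Si](c1ccccc1)(c1ccccc1)C(C)(C)C | intermediate
17 | tert-butyl (2S,3E,5E)-7-(tert-butyldiphenylsilyloxy)-2-[(E)-6-hydroxy-4-methylhex-4-enyl]-2-methylhepta-3,5-dienoate | OC/C=C(\C)CCC[C@](C)(C(=O)OC(C)(C)C)/C=C/C=C/CO[Si](c1ccccc1)(c1ccccc1)C(C)(C)C | intermediate
18 | tert-butyl (2S,3E,5E)-7-(tert-butyldiphenylsilyloxy)-2-methyl-2-[(E)-4-methyl-6-oxohex-4-enyl]hepta-3,5-dienoate | O=C/C=C(\C)CCC[C@](C)(C(=O)OC(C)(C)C)/C=C/C=C/CO[Si](c1ccccc1)(c1ccccc1)C(C)(C)C | intermediate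
19 | tert-butyl (1S,4aS,5S,6S,8aR)-6-[(tert-butyldiphenylsilyloxy)methyl]-5-formyl-1,4a-dimethyl-1,2,3,4,4a,5,6,8a-octahydronaphthalene-1-carboxylate | C[C@]12CCC[C@](C)(C(=O)OC(C)(C)C)[C@@H]1C=C[C@H](CO[Si](c3ccccc3)(c3ccccc3)C(C)(C)C)[C@@H]2C=O | intermediate
20 | tert-butyl (1S,4aS,5S,6S,8aR)-6-[(tert-butyldiphenylsilyloxy)methyl]-5-formyl-1,4a-dimethyldecahydronaphthalene-1-carboxylate | C[C@]12CCC[C@](C)(C(=O)OC(C)(C)C)[C@@H]1CC[C@H](CO[Si](c3ccccc3)(c3ccccc3)C(C)(C)C)[C@@H]2C=O | intermediate
21 | methyltriphenylphosphonium bromide | C[P+](c1ccccc1)(c1ccccc1)c1ccccc1.[Br-] | starting material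
22 | tert-butyl (1S,4aR,5S,6S,8aR)-6-[(tert-butyldiphenylsilyloxy)methyl]-5-ethenyl-1,4a-dimethyldecahydronaphthalene-1-carboxylate | C[C@]12CCC[C@](C)(C(=O)OC(C)(C)C)[C@@H]1CC[C@H](CO[Si](c3ccccc3)(c3ccccc3)C(C)(C)C)[C@@H]2C=C | intermediate
23 | tert-butyl (1S,4aR,5S,6S,8aR)-5-ethenyl-6-(hydroxymethyl)-1,4a-dimethyldecahydronaphthalene-1-carboxylate | C[C@]12CCC[C@](C)(C(=O)OC(C)(C)C)[C@@H]1CC[C@H](CO)[C@@H]2C=C | intermediate
24 | tert-butyl (1S,4aR,5S,6S,8aR)-5-ethenyl-6-formyl-1,4a-dimethyldecahydronaphthalene-1-carboxylate (8β-aldehyde) | C[C@]12CCC[C@](C)(C(=O)OC(C)(C)C)[C@@H]1CC[C@H](C=O)[C@@H]2C=C | intermediate (not isolated)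
25 | tert-butyl (1S,4aR,5S,6R,8aR)-5-ethenyl-6-formyl-1,4a-dimethyldecahydronaphthalene-1-carboxylate (8α-aldehyde) | C[C@]12CCC[C@](C)(C(=O)OC(C)(C)C)[C@@H]1CC[C@@H](C=O)[C@@H]2C=C | intermediate
26 | 1-tert-butyl hydrogen (1S,4aR,5S,6R,8aR)-5-ethenyl-1,4a-dimethyldecahydronaphthalene-1,6-dicarboxylate | C[C@]12CCC[C@](C)(C(=O)OC(C)(C)C)[C@@H]1CC[C@@H](C(=O)O)[C@@H]2C=C | intermediate
27 | di-tert-butyl (1S,4aR,5S,6R,8aR)-5-ethenyl-1,4a-dimethyldecahydronaphthalene-1,6-dicarboxylate | C[C@]12CCC[C@](C)(C(=O)OC(C)(C)C)[C@@H]1CC[C@@H](C(=O)OC(C)(C)C)[C@@H]2C=C | intermediate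
28 | 3-bromofuran-2(5H)-one | BrC1=CCOC1=O | starting material
29 | di-tert-butyl (1S,4aR,5S,6R,8aR)-5-[2-(9-borabicyclo[3.3.1]nonan-9-yl)ethyl]-1,4a-dimethyldecahydronaphthalene-1,6-dicarboxylate | C[C@]12CCC[C@](C)(C(=O)OC(C)(C)C)[C@@H]1CC[C@@H](C(=O)OC(C)(C)C)[C@@H]2CCB3C4CCCC3CCC4 | intermediate (not isolated)
30 | di-tert-butyl (1S,4aR,5S,6R,8aR)-1,4a-dimethyl-5-[2-(2-oxo-2,5-dihydrofuran-3-yl)ethyl]decahydronaphthalene-1,6-dicarboxylate | C[C@]12CCC[C@](C)(C(=O)OC(C)(C)C)[C@@H]1CC[C@@H](C(=O)OC(C)(C)C)[C@@H]2CCC3=CCOC3=O | intermediate
31 | (1S,4aR,5S,6R,8aR)-1,4a-dimethyl-5-[2-(2-oxo-2,5-dihydrofuran-3-yl)ethyl]decahydronaphthalene-1,6-dicarboxylic acid (CNP0478950.1) | C[C@]12CCC[C@](C)(C(=O)O)[C@@H]1CC[C@@H](C(=O)O)[C@@H]2CCC1=CCOC1=O | target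

## Step count and least certain steps

Total: 22 steps. Longest linear sequence: 22 steps (1 to 31).

**Step 14 (key step).** The most likely failure is insufficient discrimination between the two diene faces: the preference of the ester over the methyl group for the axial site at C4 may be too small in the transition state, so that the adduct with the opposite ring configuration relative to C4 forms alongside. Less likely is slow addition of the β,β-disubstituted enal with Lewis-acid-induced ionization of the dienyl silyl ether. Fallback: the facial choice is handed to a covalently bound controller on the dienophile. Setting out from 18, NaClO2 oxidation gives the trienoic acid F1. Its pivaloyl mixed anhydride acylates lithiated (4S)-4-benzyloxazolidin-2-one to the N-enoyl oxazolidinone F2. Me2AlCl then forms the chelated imide, whose benzyl group blocks one face of C9=C10, and the same endo cycloaddition gives the imide cycloadduct F3. LiBH4 removes the auxiliary reductively to the primary alcohol F4, and Dess–Martin oxidation returns to the route at 19.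

**Step 5.** The long, lipophilic silyloxy chain may fit the enzyme poorly, which would show as slow turnover or as incomplete or reversed selection between the enantiotopic esters. Fallback: classical resolution in place of desymmetrization. Setting out from 8, KOH (1 equiv) in MeOH gives the racemic half-ester F5. Crystallization of its salt with one enantiomer of 1-phenylethylamine, chosen by trial, gives the diastereomerically pure ammonium salt F6, and acidification returns to the route at 9.

**Step 21.** The bromolactone 28 may be consumed by the aqueous base (ring opening, conjugate addition) before transmetalation, or the alkylborane may be lost by protodeboronation. Fallback: the butenolide is built by enolate alkylation and sulfoxide elimination. Setting out from 27 (through 29), oxidation of the borane with NaBO3 gives the primary alcohol F7, and PPh3, imidazole and iodine give the iodide F8. F8 alkylates the lithium enolate of 3-(phenylsulfanyl)oxolan-2-one (LiN(SiMe3)2, THF/HMPA) to the α-phenylsulfanyl lactone F9. Oxidation with mCPBA gives the sulfoxide F10, and thermal syn-elimination in toluene places the double bond in the ring and returns to the route at 30.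

**Step 16.** The basic ylide may enolize the hindered aldehyde, which sits next to a quaternary carbon and an axial substituent, instead of adding to it; this would show as loss of configuration at C9 or recovered aldehyde. Fallback: Peterson olefination through a non-basic nucleophile. Setting out from 20, Me3SiCH2MgCl with CeCl3 in THF adds to the aldehyde to give the β-hydroxysilane F11 (either carbinol epimer), and KH in THF effects syn-elimination and returns to the route at 22.

## Further compounds

F1 | step 14 | (2E,7S,8E,10E)-7-(tert-butoxycarbonyl)-12-(tert-butyldiphenylsilyloxy)-3,7-dimethyldodeca-2,8,10-trienoic acid | OC(=O)/C=C(\C)CCC[C@](C)(C(=O)OC(C)(C)C)/C=C/C=C/CO[Si](c1ccccc1)(c1ccccc1)C(C)(C)C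
F2 | step 14 | tert-butyl (2S,3E,5E)-2-[(E)-6-[(4S)-4-benzyl-2-oxooxazolidin-3-yl]-4-methyl-6-oxohex-4-enyl]-7-(tert-butyldiphenylsilyloxy)-2-methylhepta-3,5-dienoate | O=C(/C=C(\C)CCC[C@](C)(C(=O)OC(C)(C)C)/C=C/C=C/CO[Si](c1ccccc1)(c1ccccc1)C(C)(C)C)N1[C@@H](Cc2ccccc2)COC1=O
F3 | step 14 | tert-butyl 5-[(4S)-4-benzyl-2-oxooxazolidine-3-carbonyl]-6-[(tert-butyldiphenylsilyloxy)methyl]-1,4a-dimethyl-1,2,3,4,4a,5,6,8a-octahydronaphthalene-1-carboxylate, ring stereocentres as in 19 | C[C@]12CCC[C@](C)(C(=O)OC(C)(C)C)[C@@H]1C=C[C@H](CO[Si](c3ccccc3)(c3ccccc3)C(C)(C)C)[C@@H]2C(=O)N4[C@@H](Cc5ccccc5)COC4=O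
F4 | step 14 | tert-butyl (1S,4aS,5S,6S,8aR)-6-[(tert-butyldiphenylsilyloxy)methyl]-5-(hydroxymethyl)-1,4a-dimethyl-1,2,3,4,4a,5,6,8a-octahydronaphthalene-1-carboxylate | C[C@]12CCC[C@](C)(C(=O)OC(C)(C)C)[C@@H]1C=C[C@H](CO[Si](c3ccccc3)(c3ccccc3)C(C)(C)C)[C@@H]2CO
F5 | step 5 | racemic 2-[(E)-6-(tert-butyldimethylsilyloxy)-4-methylhex-4-enyl]-3-methoxy-2-methyl-3-oxopropanoic acid | CC(C)(C)[Si](C)(C)OC/C=C(\C)CCCC(C)(C(=O)O)C(=O)OC
F6 | step 5 | 1-phenylethylammonium salt of the (2R)-half-ester 9, hand of the amine not drawn | CC(C)(C)[Si](C)(C)OC/C=C(\C)CCC[C@](C)(C(=O)[O-])C(=O)OC.CC([NH3+])c1ccccc1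
F7 | step 21 | di-tert-butyl (1S,4aR,5S,6R,8aR)-5-(2-hydroxyethyl)-1,4a-dimethyldecahydronaphthalene-1,6-dicarboxylate | C[C@]12CCC[C@](C)(C(=O)OC(C)(C)C)[C@@H]1CC[C@@H](C(=O)OC(C)(C)C)[C@@H]2CCO
F8 | step 21 | di-tert-butyl (1S,4aR,5S,6R,8aR)-5-(2-iodoethyl)-1,4a-dimethyldecahydronaphthalene-1,6-dicarboxylate | C[C@]12CCC[C@](C)(C(=O)OC(C)(C)C)[C@@H]1CC[C@@H](C(=O)OC(C)(C)C)[C@@H]2CCI
F9 | step 21 | di-tert-butyl (1S,4aR,5S,6R,8aR)-1,4a-dimethyl-5-[2-(2-oxo-3-phenylsulfanyloxolan-3-yl)ethyl]decahydronaphthalene-1,6-dicarboxylate, both epimers at the lactone carbon | C[C@]12CCC[C@](C)(C(=O)OC(C)(C)C)[C@@H]1CC[C@@H](C(=O)OC(C)(C)C)[C@@H]2CCC3(Sc4ccccc4)CCOC3=O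
F10 | step 21 | di-tert-butyl (1S,4aR,5S,6R,8aR)-5-[2-[3-(benzenesulfinyl)-2-oxooxolan-3-yl]ethyl]-1,4a-dimethyldecahydronaphthalene-1,6-dicarboxylate, mixture of sulfoxide diastereomers | C[C@]12CCC[C@](C)(C(=O)OC(C)(C)C)[C@@H]1CC[C@@H](C(=O)OC(C)(C)C)[C@@H]2CCC3(S(=O)c4ccccc4)CCOC3=O
F11 | step 16 | tert-butyl 6-[(tert-butyldiphenylsilyloxy)methyl]-5-(1-hydroxy-2-trimethylsilylethyl)-1,4a-dimethyldecahydronaphthalene-1-carboxylate, ring stereocentres as in 20, either carbinol epimer | C[C@]12CCC[C@](C)(C(=O)OC(C)(C)C)[C@@H]1CC[C@H](CO[Si](c3ccccc3)(c3ccccc3)C(C)(C)C)[C@@H]2C(O)C[Si](C)(C)C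
A1 | alternative 1 | tert-butyl (E)-6-methyl-7-oxohept-5-enoate | O=C/C(C)=C/CCCC(=O)OC(C)(C)C
A2 | alternative 1 | (E)-1-(dimethylamino)-3-(tert-butyldimethylsilyloxy)buta-1,3-diene | CN(C)/C=C/C(=C)O[Si](C)(C)C(C)(C)C
A3 | alternative 1 | tert-butyl 4-(2-formyl-2-methyl-5-oxocyclohex-3-en-1-yl)butanoate, C5 and C10 as in 31 | C[C@]1(C=O)C=CC(=O)C[C@@H]1CCCC(=O)OC(C)(C)C
A4 | alternative 2 | (6R)-6-[(E)-5-(tert-butyldimethylsilyloxy)pent-2-en-2-yl]-3-methyloxan-2-one, either configuration at C3 | CC1CC[C@H](/C(C)=C/CCO[Si](C)(C)C(C)(C)C)OC1=O
A5 | alternative 2 | 2-[2-(tert-butyldimethylsilyloxy)ethyl]-1,3-dimethylcyclohex-3-ene-1-carboxylic acid, C4 and C5 as in 31 | CC1=CCC[C@](C)(C(=O)O)[C@@H]1CCO[Si](C)(C)C(C)(C)C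
A6 | alternative 3 | 7-tert-butyl 1-methyl (2Z)-6-[(4E)-1-(tert-butyldimethylsilyloxy)-4-methylhepta-4,6-dien-3-yl]-2-methylhept-2-enedioate, C8 and C9 as in 31 | C=C/C=C(\C)[C@@H](CCO[Si](C)(C)C(C)(C)C)[C@H](C(=O)OC(C)(C)C)CC/C=C(/C)C(=O)OC
A7 | alternative 3 | trans-fused octalin with C1=C2 alkene, C19 methyl ester, C17 tert-butyl ester and C12 silyl ether, stereocentres as in 31 | C[C@]12C=CC[C@](C)(C(=O)OC)[C@@H]1CC[C@@H](C(=O)OC(C)(C)C)[C@@H]2CCO[Si](C)(C)C(C)(C)C
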